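**Target:** (2S,3R)-3-[(2S,3R)-5,7-dihydroxy-2-(4-hydroxyphenyl)-4-oxochroman-3-yl]-7-hydroxy-2-(4-hydroxyphenyl)chroman-4-one; both pyranone rings are 2,3-trans and the two halves have the same sense (2S,3R / 2''S,3''R).

**Retrosynthetic overview**
1. 12 ⇐ 11, its penta-O-benzyl ether (neutral hydrogenolysis last).
2. 11 ⇐ diketone 6 + 2 × aldehyde 7 by cutting four bonds at once (C2–C3, O1–C2, C2''–C3'', O1''–C2''): an amine-catalysed double aldol-condensation/oxa-Michael cascade closes both pyranone rings in one operation; C2/C2'' are catalyst-set, C3/C3'' follow by thermodynamic trans protonation.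
3. 6 ⇐ 5 (chelation-controlled tri-O-benzylation) ⇐ 3 + 4 ⇐ 1 + 2 (two Friedel–Crafts acylations; the CH2–CH2 of succinic anhydride becomes the C3–C3'' bond).
4. Ring order: the A rings (resorcinol, phloroglucinol) and B rings (aldehyde) are bought; the two C rings are formed last and together.

The catalyst enantiomer that gives the 2S/2''S series in step 4 is chosen by a model run; both enantiomers are commercial.

**Step 1**
Reactants: 1 resorcinol; 2 succinic anhydride
Product: 3 4-(2,4-dihydroxyphenyl)-4-oxobutanoic acid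
Conditions: AlCl3 (3 equiv), PhNO2, 0 → 60 °C; aq. HCl
Reagents that add atoms: none
Why: Friedel–Crafts (Haworth-type) acylation by the AlCl3-opened anhydride occurs at C4 of resorcinol (para to one OH, ortho to the other) and stops at the keto acid because the acylated ring and the aluminium carboxylate are deactivated.

**Step 2**
Reactants: 3 4-(2,4-dihydroxyphenyl)-4-oxobutanoic acid; 4 phloroglucinol
Product: 5 1-(2,4-dihydroxyphenyl)-4-(2,4,6-trihydroxyphenyl)butane-1,4-dione
Conditions: BF3·OEt2 (neat, as solvent), 70 °C; aq. NaOAc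
Reagents that add atoms: none
Why: BF3-mediated Friedel–Crafts C-acylation of the very nucleophilic, symmetric phloroglucinol by the free carboxylic acid (Nencki/deoxybenzoin-type conditions) has no regiochemical issue, and BF2 chelation of each o-hydroxyaryl ketone prevents over-acylation.

**Step 3**
Reactants: 5 1-(2,4-dihydroxyphenyl)-4-(2,4,6-trihydroxyphenyl)butane-1,4-dione
Product: 6 1-[4-(benzyloxy)-2-hydroxyphenyl]-4-[2,4-bis(benzyloxy)-6-hydroxyphenyl]butane-1,4-dione
Conditions: BnBr (3.05 equiv), K2CO3, DMF, 0 °C → rt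
Reagents that add atoms: benzyl bromide, BrCc1ccccc1
Why: Williamson etherification under chelation control, because the one OH on each ring that is hydrogen-bonded to its ketone is much less reactive towards K2CO3/BnBr, so exactly the three non-chelated phenols are benzylated and the two cyclisation nucleophiles stay free.

**Step 4**
Reactants: 6 1-[4-(benzyloxy)-2-hydroxyphenyl]-4-[2,4-bis(benzyloxy)-6-hydroxyphenyl]butane-1,4-dione; 7 4-(benzyloxy)benzaldehyde (2 equiv incorporated)
Product: 11 (2S,3R,2''S,3''R)-penta-O-benzyl-3,3''-biflavanone, via monobenzylidene diketone 8 (not isolated), via 3-phenacylflavanone 9 (not isolated), via flavanone–chalcone hybrid 10 (not isolated)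
Conditions: 7 (2.5 equiv), 5-(pyrrolidin-2-yl)-1H-tetrazole (30 mol %, as whichever enantiomer delivers 2S,2''S), 4 Å MS, CHCl3–DMSO 4:1, 40 °C; SiO2, then recrystallisation
Reagents that add atoms: none
Why: Proposed new method: a double Kabbe-type cascade in which the chiral pyrrolidine condenses each o-hydroxyaryl ketone with 7 (enamine aldol/Mannich addition, then dehydration) to an α-branched unsaturated iminium ion that is closed at once by the neighbouring phenol in a 6-endo oxa-Michael addition, the tetrazolate hydrogen-bonding the phenolic OH so that one helical half-chair transition state is preferred and C2, then C2'', are set S under catalyst control, while C3 and C3'' are set by protonation of the enamine/enol and equilibrate to the 2,3-trans (R) arrangement without touching C2; because both C2 centres are set by the same catalyst, most of the minor sense ends up in the separable unlike (2S,2''R) diastereomer (Horeau-type amplification), and the hindered α-branched product ketones re-form iminium ions only slowly, which limits retro-oxa-Michael scrambling; the closest known reactions are the pyrrolidine-mediated Kabbe synthesis of chroman-4-ones and flavanones from 2'-hydroxyaryl ketones, proline-type aldol condensation, and amine-catalysed enantioselective intramolecular oxa-Michael cyclisation.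

**Step 5**
Reactants: 11 (2S,3R,2''S,3''R)-penta-O-benzyl-3,3''-biflavanone
Product: 12 (2S,3R)-3-[(2S,3R)-5,7-dihydroxy-2-(4-hydroxyphenyl)-4-oxochroman-3-yl]-7-hydroxy-2-(4-hydroxyphenyl)chroman-4-one
Conditions: H2 (1 atm), 10 % Pd/C, EtOAc–MeOH, rt
Reagents that add atoms: none
Why: Hydrogenolysis of the five aryl benzyl ethers under neutral conditions, where neither C2 (no base for quinone-methide or retro-oxa-Michael opening) nor C3 (no enolisation) can epimerise and the aryl ketones are not reduced at 1 atm.

**Compound list**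
1 | resorcinol | Oc1cccc(O)c1 | starting material
2 | succinic anhydride | O=C1CCC(=O)O1 | starting material
3 | 4-(2,4-dihydroxyphenyl)-4-oxobutanoic acid | OC(=O)CCC(=O)c1ccc(O)cc1O | intermediate
4 | phloroglucinol | Oc1cc(O)cc(O)c1 | starting material
5 | 1-(2,4-dihydroxyphenyl)-4-(2,4,6-trihydroxyphenyl)butane-1,4-dione | O=C(CCC(=O)c1c(O)cc(O)cc1O)c1ccc(O)cc1O | intermediate
6 | 1-[4-(benzyloxy)-2-hydroxyphenyl]-4-[2,4-bis(benzyloxy)-6-hydroxyphenyl]butane-1,4-dione | O=C(CCC(=O)c1c(O)cc(OCc2ccccc2)cc1OCc1ccccc1)c1ccc(OCc2ccccc2)cc1O | intermediate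
7 | 4-(benzyloxy)benzaldehyde | O=Cc1ccc(OCc2ccccc2)cc1 | starting material
8 | (E)-2-[4-(benzyloxy)benzylidene]-1-[4-(benzyloxy)-2-hydroxyphenyl]-4-[2,4-bis(benzyloxy)-6-hydroxyphenyl]butane-1,4-dione | O=C(/C(CC(=O)c1c(O)cc(OCc2ccccc2)cc1OCc1ccccc1)=C/c1ccc(OCc2ccccc2)cc1)c1ccc(OCc2ccccc2)cc1O | intermediate (not isolated)
9 | (2S,3R)-7-(benzyloxy)-2-[4-(benzyloxy)phenyl]-3-{2-[2,4-bis(benzyloxy)-6-hydroxyphenyl]-2-oxoethyl}chroman-4-one | O=C1c2ccc(OCc3ccccc3)cc2O[C@H](c2ccc(OCc3ccccc3)cc2)[C@H]1CC(=O)c1c(O)cc(OCc2ccccc2)cc1OCc1ccccc1 | intermediate (not isolated)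
10 | (2S,3R)-7-(benzyloxy)-2-[4-(benzyloxy)phenyl]-3-{(E)-1-[2,4-bis(benzyloxy)-6-hydroxybenzoyl]-2-[4-(benzyloxy)phenyl]vinyl}chroman-4-one | O=C1c2ccc(OCc3ccccc3)cc2O[C@H](c2ccc(OCc3ccccc3)cc2)[C@H]1/C(=C\c1ccc(OCc2ccccc2)cc1)C(=O)c1c(O)cc(OCc2ccccc2)cc1OCc1ccccc1 | intermediate (not isolated)
11 | (2S,3R)-7-(benzyloxy)-2-[4-(benzyloxy)phenyl]-3-{(2S,3R)-5,7-bis(benzyloxy)-2-[4-(benzyloxy)phenyl]-4-oxochroman-3-yl}chroman-4-one | O=C1c2ccc(OCc3ccccc3)cc2O[C@H](c2ccc(OCc3ccccc3)cc2)[C@H]1[C@H]1C(=O)c2c(OCc3ccccc3)cc(OCc3ccccc3)cc2O[C@@H]1c1ccc(OCc2ccccc2)cc1 | intermediate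
12 | (2S,3R)-3-[(2S,3R)-5,7-dihydroxy-2-(4-hydroxyphenyl)-4-oxochroman-3-yl]-7-hydroxy-2-(4-hydroxyphenyl)chroman-4-one | O=C1c2ccc(O)cc2O[C@H](c2ccc(O)cc2)[C@H]1[C@H]1C(=O)c2c(O)cc(O)cc2O[C@@H]1c1ccc(O)cc1 | target

**Totals:** 5 steps; longest linear sequence 5 steps (1 → 3 → 5 → 6 → 11 → 12).

**Steps most likely to fail, with fallbacks**

Step 4 (highest risk). The second condensation is at a hindered CH2 next to a di-ortho-substituted aryl ketone and may stall at 9. The selectivity per ring closure is unproven and is only rescued by the diastereomer amplification. Intermediate 8 can also drift to an ene-dione or a furan. Fallback, setting out from 6 and returning at 11: both chelated phenols of 6 are masked with MOMCl/NaH to give the bis-MOM diketone F1. A KOH-mediated double Claisen–Schmidt condensation with 7 then gives the isolable protected (E,E)-bis-chalcone F2, which cannot cyclise. HCl in MeOH–THF removes the MOM groups to the free bis(2'-hydroxychalcone) F3, which closes both rings under the same acidic, thermodynamic conditions to the racemic trans,trans pentabenzyl biflavanone mixture F4. Chromatography removes the unlike diastereomer and preparative chiral SFC of the like racemate delivers 11; the unwanted isomers can be re-equilibrated with base and recycled.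

Step 2. Hot BF3 can cyclodehydrate the product 1,4-diketone to a 2,5-diarylfuran (Paal–Knorr) or give low conversion of the γ-keto acid. Fallback, setting out from 1 and returning at 5: a Houben–Hoesch sequence at 0 °C, in which the second ketone stays masked as an iminium salt until aqueous hydrolysis. Resorcinol 1 and excess succinonitrile (ZnCl2, HCl gas, Et2O) give the ketiminium chloride of the resorcinol–succinonitrile adduct F5, which precipitates and is hydrolysed in hot water to 4-(2,4-dihydroxyphenyl)-4-oxobutanenitrile F6. A second Hoesch reaction of F6 with phloroglucinol 4 gives the ketiminium chloride of diketone 5 F7, whose hydrolysis gives 5.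

Step 3. The tribenzylation can give statistical mixtures (under-alkylation, or alkylation of a chelated OH) that are hard to separate. Fallback, setting out from 5 and returning at 12: the A-ring protection is dropped. The step-4 cascade is run directly on pentahydroxy diketone 5 with 7 (Kabbe-type condensations tolerate free, non-participating phenols) to give the 4',4'''-di-O-benzyl ether of 12 F8. The same hydrogenolysis as in step 5 then gives 12.

**Further compounds**
F1 | step 4 | bis-MOM diketone | O=C(CCC(=O)c1c(OCOC)cc(OCc2ccccc2)cc1OCc1ccccc1)c1ccc(OCc2ccccc2)cc1OCOC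
F2 | step 4 | protected (E,E)-bis-chalcone | O=C(c1ccc(OCc2ccccc2)cc1OCOC)/C(=C/c1ccc(OCc2ccccc2)cc1)/C(=C\c1ccc(OCc2ccccc2)cc1)C(=O)c1c(OCOC)cc(OCc2ccccc2)cc1OCc1ccccc1
F3 | step 4 | free bis(2'-hydroxychalcone) | O=C(c1ccc(OCc2ccccc2)cc1O)/C(=C/c1ccc(OCc2ccccc2)cc1)/C(=C\c1ccc(OCc2ccccc2)cc1)C(=O)c1c(O)cc(OCc2ccccc2)cc1OCc1ccccc1
F4 | step 4 | racemic trans,trans pentabenzyl biflavanone mixture | O=C1c2ccc(OCc3ccccc3)cc2OC(c2ccc(OCc3ccccc3)cc2)C1C1C(=O)c2c(OCc3ccccc3)cc(OCc3ccccc3)cc2OC1c1ccc(OCc2ccccc2)cc1
F5 | step 2 | ketiminium chloride of the resorcinol–succinonitrile adduct | N#CCCC(=[NH2+])c1ccc(O)cc1O.[Cl-]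
F6 | step 2 | 4-(2,4-dihydroxyphenyl)-4-oxobutanenitrile | N#CCCC(=O)c1ccc(O)cc1O
F7 | step 2 | ketiminium chloride of diketone 5 | [NH2+]=C(CCC(=O)c1ccc(O)cc1O)c1c(O)cc(O)cc1O.[Cl-]
F8 | step 3 | 4',4'''-di-O-benzyl ether of 12 | O=C1c2ccc(O)cc2O[C@H](c2ccc(OCc3ccccc3)cc2)[C@H]1[C@H]1C(=O)c2c(O)cc(O)cc2O[C@@H]1c1ccc(OCc2ccccc2)cc1
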